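## Structural features

AKML B is a 24-membered macrolactone: C1 to C23 and the ester oxygen form the ring, and C24 is the methyl group on the (R)-configured lactone carbinol C23. Two cis double bonds lie in the ring, the conjugated C2=C3 of a Z-enoate and the isolated C18=C19, which an eight-methylene tether (C10–C17) separates from the polar sector. The polar sector C5–C9 has five contiguous oxygenated stereocentres: the C5 carbinol (S), the cis-oxirane C6 (S)/C7 (R) and the syn-diol C8 (S)/C9 (R). C5–OH is erythro to the oxirane; if C5–C9 are folded into a pyran through O9, the C8 hydroxyl is cis to the C10 chain and trans to the oxirane. The fragile groups are the oxirane between two free carbinols (migration under base, opening under strong acid), the Z-enoate (Z to E isomerisation when the acyl group is activated), and the C5 hydroxyl, which is δ to the lactone carbonyl across a cis double bond and can contract the ring to a six-membered lactone under base. The real difficulty is the C5–C9 array: five adjacent heteroatom-bearing centres with no carbon branch to relay stereochemistry, and C23 too remote to help. The key step exploits the fact that C5, the cis C6=C7 unit, C8 and the C9 carbinol form a cis-2-ene-1,4-dioxygenated unit next to a carbinol. This is the pattern released when a 2,5-disubstituted furan bearing a furfuryl alcohol is oxidised: the furan carbons become C5–C8, the C9 hydroxyl closes on C5, and the ring (O9, C9, C8, C7, C6, C5) gives C8, C7, C6 and finally C5 two faces that C9 alone distinguishes.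

## Logic of the disconnections

The O–H bonds at C5, C8 and C9 of 36 are traced to O–Si bonds in 35, and the C1–O23 ester bond of 35 is cut to give 33. Silyl ethers are the only masks that leave under fluoride conditions mild enough for the oxirane and the Z-enoate. The cut turns the large ring into an open chain. The forward ring closure must proceed with retention at C23 and without isomerising C2=C3, and the last step must not be basic.

The C2=C3 bond of 33 is cut, through 32, to the C3 aldehyde of 31 and a two-carbon phosphonoacetate; 31 goes back to 30 and 30 to 29 by oxidation-level and protecting-group changes only. Installing the enoate late avoids carrying a Michael acceptor through the synthesis. The forward steps need a kinetically Z-selective olefination, one oxidant that removes both benzylic ethers of 29, and oxidation of the primary C3 alcohol of 30 beside the free C23 carbinol.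

The O–Si bonds of 29 and the C5–H bond of 28 are removed to reach the C5 carbonyl of 27, which is the ring–chain tautomer of 26. With C5 at the carbonyl level the acyclic array is recognised as a pyran closed through O9, so the five-centre open-chain problem becomes a ring problem with one centre fewer. The forward reduction must deliver hydride under chelation between the carbonyl and oxirane oxygens to give the erythro relationship.

The C5–OH bond of 26 is exchanged for the C5–OMe bond of 25, and the C8–O bond of 25 is reconnected, through 24, with the opposite configuration in 23. In the pyran the oxirane can be made by hydroxyl direction only if C8–OH is cis to it, whereas the target needs them trans. The forward steps therefore need a clean SN2 inversion at a hindered carbinol, ester cleavage without oxirane migration, and ketal hydrolysis without oxirane opening.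

The C18=C19 bond of 23 is cut to the aldehyde carbon of 14 and the ylide carbon of 22, made from 21. An isolated cis alkene is the retron of a non-stabilised Wittig reaction, and the cut removes the whole C19–C24 piece with its remote stereocentre. The forward step must be Z-selective and tolerate the free C8 hydroxyl.

From 14 (the C18 aldehyde of 13), the two oxirane C–O bonds of 13, the C8–H bond of 12 and the C5–OMe bond of 11 are removed in turn to reach 10. Each forward operation is a face-selective event on a ring π bond, so three stereocentres disappear in this direction. The forward steps require hydride to reach C8 on the ring face that leaves the hydroxyl trans to C10, oxygen to be delivered to C6=C7 syn to that hydroxyl, and C5 to be masked during the reduction.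

The C5–O9 bond of 10 is cut and the ene-dione 9 is folded back into the aromatic ring of 8. One ring, a cis alkene and two carbonyl groups collapse into a stable heteroaromatic that is easily substituted at both α positions. The forward oxidation must act on the furan only, in the presence of an anisyl ring and a silyl ether, and must not touch C9.

The C9–H bond of 8 leads to the ketone 7, and the C8–C9 bond of 7 is cut to the metalated furan 6 (from 5) and the amide 3. A heteroaryl alkyl ketone is an ideal substrate for catalytic asymmetric transfer hydrogenation, the only point at which absolute configuration enters the C5–C9 sector. The forward steps need mono-addition to the amide and high enantioselectivity.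

3 is reduced to 2 and then 1 by O–Si and C–N disconnections, and 5 to 4 by an ether disconnection. 21 goes back through 20, 19 and 17 to 16 by C–P, C–iodide, C19–O and ether disconnections, and the C21–C22 bond of 16 is cut to 15 and an allyl nucleophile. The chiral-pool oxirane supplies C23; its opening must occur at the CH2 carbon and the hydroboration must be anti-Markovnikov.

## Other disconnections considered

Alternative 1: The cut is made at C18–C19 at the alkyne oxidation level, so that the ring is closed by alkyne metathesis instead of lactonisation. In the forward direction the diyne ester A1, methyl-capped at both alkynes, would be treated with p-MeOC6H4C≡Mo(OSiPh3)3 and 5 Å molecular sieves in toluene to give the cycloalkyne A2 with loss of a volatile dialkylalkyne. Semi-hydrogenation over Pd/CaCO3 poisoned with Pb(OAc)2 and quinoline would then converge on 35.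
- In its favour: the ring closes at a remote, unfunctionalised site; the ester bond is made intermolecularly; C23 is never at risk. The cis geometry of C18=C19 comes from syn hydrogenation rather than from the kinetic selectivity of a Wittig reaction, and on this point it is better than the chosen plan.
- Against it here: both alkyne termini must be built and capped, the catalyst is moisture-sensitive, and the semi-hydrogenation must spare the Z-enoate.
- Comparison: it says nothing about how C5–C9 are made, so it is an endgame variant that could sit on top of the furan route. Mechanistically it is equal in functional-group tolerance. In step economy it is expected to cost two or three extra steps for alkyne installation and reduction.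

Alternative 2: The cut is the C6–C7 bond. The (S)-α-silyloxy aldehyde A3 would add (Z)-γ-chloroallyl-B(Ipc)2 at low temperature to give the syn-chlorohydrin A4, which DBU would close in the same flask to the cis-vinyl oxirane A5.
- In its favour: one flask forms a C–C bond and both oxirane stereocentres under reagent control, and no inversion is needed. As a key step it creates two stereocentres directly, whereas the furan oxidation creates none, so on this count it is the stronger step.
- Against it here: C5 must come from a separate source and sits α to an aldehyde, the reagent is made in situ at very low temperature, and the vinyl oxirane is a reactive allylic electrophile. C8 and C9 would still have to be installed from the vinyl group, for example by chain extension and a face-selective dihydroxylation next to the oxirane, where matching is uncertain.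
- Comparison: the chosen plan derives all five centres from one catalytic reduction by relay through a ring, at the price of one inversion and ketal handling. Alternative 2 needs three independent sources of chirality. The overall step count is expected to be similar.

Alternative 3: The cuts are C1–C2 and C1–O23, with carbon monoxide as C1. The Z-alkenyl iodide A6, which would come from 31 by a Z-selective iodo-olefination, would undergo oxidative addition to zerovalent palladium (Pd(PPh3)4) under CO with Et3N. The acylpalladium would be captured by the C23 hydroxyl to give A7, which is identical with 35.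
- In its favour: no seco-acid is made, no ester is hydrolysed, and no activated Z-enoate meets a nucleophilic catalyst. It needs two steps from 31 where the chosen plan needs three, and on step count and Z-integrity it is better.
- Against it here: capture of an acylpalladium by a remote secondary alcohol at high dilution is slow, intermolecular ester formation and reduction compete, and the catalyst must survive under CO at low concentration. Large-ring precedent is thinner than for anhydride-based lactonisation.
- Comparison: on structure it is equal, because it shares the furan oxidation and all the stereochemical logic. It is mechanistically more economical but less certain for a 24-membered ring.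

Key step: step 6

Remark 1: positional numbers C1–C24 follow the seco-acid chain (C1 lactone carbonyl, C23 lactone carbinol, C24 methyl).
Remark 2: 10-hydroxydecanoic acid is taken as a catalogue chemical; decane-1,10-diol would reach the same amide in one further step.
Remark 3: the Luche reduction is taken to deliver hydride to the ring face anti to the axial anomeric methoxy group, which places the new C8 hydroxyl trans to the C10 chain; this sense is what makes the later inversion at C8 necessary.
Remark 4: methyl ketals 11–14 and 23–25 are drawn as the anomer with OMe trans to the C10 chain (anomeric effect); the other anomer would serve equally, because C5 returns to the carbonyl level in step 19.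
Remark 5: the precursor 8 keeps a non-participating ether at C3, and its C18 silyl ether is chosen so that it leaves during the ketal formation of step 7.

Step 1
Reactants: 1 10-hydroxydecanoic acid
Product: 2 10-hydroxy-N-methoxy-N-methyldecanamide
Conditions: MeNH(OMe)·HCl, EDCI·HCl, HOBt (cat.), N-methylmorpholine, CH2Cl2, 0 °C to rt
Reagents that add atoms: N,O-dimethylhydroxylamine hydrochloride, CNOC.Cl
Why: Carbodiimide amidation; the amine outcompetes the remote primary hydroxyl for the activated ester, so the Weinreb amide should form without protection.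

Step 2
Reactants: 2 10-hydroxy-N-methoxy-N-methyldecanamide
Product: 3 10-(tert-butyldimethylsilyloxy)-N-methoxy-N-methyldecanamide
Conditions: TBSCl, imidazole, DMF, rt
Reagents that add atoms: tert-butyldimethylsilyl chloride, CC(C)(C)[Si](C)(C)Cl
Why: Standard silylation of a primary alcohol; the ether masks C18–OH against the organolithium of step 4.

Step 3
Reactants: 4 2-(furan-2-yl)ethanol
Product: 5 2-[2-(4-methoxybenzyloxy)ethyl]furan
Conditions: NaH, 4-MeOC6H4CH2Cl, Bu4NI (cat.), THF, 0 °C to rt
Reagents that add atoms: 4-methoxybenzyl chloride, COc1ccc(CCl)cc1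
Why: Williamson etherification under basic conditions spares the acid-sensitive furan and gives a C3 ether that cannot add to C5 later.

Step 4
Reactants: 5 2-[2-(4-methoxybenzyloxy)ethyl]furan; 3 10-(tert-butyldimethylsilyloxy)-N-methoxy-N-methyldecanamide
Product: 7 10-(tert-butyldimethylsilyloxy)-1-{5-[2-(4-methoxybenzyloxy)ethyl]furan-2-yl}decan-1-one, via 5-lithiofuran 6 (not isolated)
Conditions: n-BuLi, THF, −78 to 0 °C; then 3, −78 to 0 °C; aq. NH4Cl
Reagents that add atoms: none
Why: α-Lithiation of the 2-alkylfuran at its free α position followed by Weinreb ketone synthesis forms the C8–C9 bond; the chelated tetrahedral adduct prevents a second addition.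

Step 5
Reactants: 7 10-(tert-butyldimethylsilyloxy)-1-{5-[2-(4-methoxybenzyloxy)ethyl]furan-2-yl}decan-1-one
Product: 8 (1R)-10-(tert-butyldimethylsilyloxy)-1-{5-[2-(4-methoxybenzyloxy)ethyl]furan-2-yl}decan-1-ol
Conditions: RuCl(p-cymene)[(R,R)-TsDPEN] (1 mol %), HCO2H/Et3N (5:2), CH2Cl2, rt
Reagents that add atoms: none
Why: Noyori asymmetric transfer hydrogenation of a heteroaryl alkyl ketone; the furyl group takes the aryl position in the CH–π-stabilised transition state, so the (R,R) catalyst should give the (R)-carbinol at C9.

Step 6
Reactants: 8 (1R)-10-(tert-butyldimethylsilyloxy)-1-{5-[2-(4-methoxybenzyloxy)ethyl]furan-2-yl}decan-1-ol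
Product: 10 (2R)-2-[9-(tert-butyldimethylsilyloxy)nonyl]-6-hydroxy-6-[2-(4-methoxybenzyloxy)ethyl]-2H-pyran-3(6H)-one, via Z-enedione 9 (not isolated)
Conditions: NBS, NaHCO3, NaOAc, THF/H2O (4:1), 0 °C
Reagents that add atoms: water, O
Why: NBS delivers electrophilic bromine to an α carbon of the electron-rich furan, water adds at the other α carbon, and loss of HBr (taken up by the buffer) opens the 2,5-dihydrofuran to the Z-enedione 9, in which C5 and C8 are carbonyl carbons. The closest known reaction type is the Achmatowicz rearrangement of 2,5-disubstituted furfuryl alcohols to 6-hydroxy-2H-pyran-3(6H)-ones. The single ring is closed by 6-exo-trig attack of the C9 hydroxyl oxygen on the C5 carbonyl carbon, which forms the C5–O9 bond as a hemiketal and leaves C8 as the enone carbonyl. No stereocentre of the target is created: the anomeric carbon C5 equilibrates and later returns to the carbonyl level, and C9 keeps its (R) configuration because none of its bonds is broken. The C6=C7 geometry can only be cis, because both carbons were adjacent ring atoms of the furan and remain ring atoms of the pyranone. The step needs chemoselectivity for the furan over the anisyl ring and the silyl ether; the much higher nucleophilicity of the furan, one equivalent of oxidant at 0 °C and the buffer secure it. The ether at C3 is essential, since a free C3 hydroxyl would be captured by C5 as a spiroketal.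

Step 7
Reactants: 10 (2R)-2-[9-(tert-butyldimethylsilyloxy)nonyl]-6-hydroxy-6-[2-(4-methoxybenzyloxy)ethyl]-2H-pyran-3(6H)-one
Product: 11 (2R,6S)-2-(9-hydroxynonyl)-6-methoxy-6-[2-(4-methoxybenzyloxy)ethyl]-2H-pyran-3(6H)-one
Conditions: CSA (0.2 equiv), HC(OMe)3, MeOH, 0 °C to rt; Et3N quench
Reagents that add atoms: methanol, CO
Why: Acid-catalysed ketal exchange through the ring oxocarbenium ion should give the methyl ketal with OMe axial (anomeric effect) and trans to the C10 chain. The same acidic methanol cleaves the primary silyl ether, so C18–OH is released in the same operation while the benzylic ether stays.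

Step 8
Reactants: 11 (2R,6S)-2-(9-hydroxynonyl)-6-methoxy-6-[2-(4-methoxybenzyloxy)ethyl]-2H-pyran-3(6H)-one
Product: 12 (2R,3S,6S)-2-(9-hydroxynonyl)-6-methoxy-6-[2-(4-methoxybenzyloxy)ethyl]-3,6-dihydro-2H-pyran-3-ol
Conditions: NaBH4, CeCl3·7H2O, MeOH, −78 °C
Reagents that add atoms: none
Why: Luche 1,2-reduction of the enone; axial hydride attack anti to the axial methoxy group should give the pseudo-equatorial C8 hydroxyl trans to the C10 chain (substrate control from C9). The ketal prevents reduction at C5.

Step 9
Reactants: 12 (2R,3S,6S)-2-(9-hydroxynonyl)-6-methoxy-6-[2-(4-methoxybenzyloxy)ethyl]-3,6-dihydro-2H-pyran-3-ol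
Product: 13 C6–C7 epoxide of 12 (oxirane oxygen cis to C8–OH and to OMe; trans to the C10 chain)
Conditions: VO(acac)2 (5 mol %), t-BuOOH, CH2Cl2, 0 °C to rt
Reagents that add atoms: tert-butyl hydroperoxide, CC(C)(C)OO
Why: Hydroxyl-directed epoxidation of a cyclic allylic alcohol; the vanadium alkoxide at C8 delivers the peroxide oxygen intramolecularly to the alkene face syn to C8–OH, which sets C6 and C7. The neutral conditions spare the ketal and the primary alcohol.

Step 10
Reactants: 13 C6–C7 epoxide of 12
Product: 14 C18 aldehyde of 13 (C8–OH free)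
Conditions: TEMPO (10 mol %), PhI(OAc)2, CH2Cl2, rt
Reagents that add atoms: none
Why: Oxoammonium oxidation is selective for the unhindered primary alcohol over the hindered secondary C8 carbinol and stops at the aldehyde.

Step 11
Reactants: 15 (R)-2-methyloxirane
Product: 16 (2R)-hex-5-en-2-ol
Conditions: CH2=CHCH2MgBr, CuI (10 mol %), THF, −40 to 0 °C; aq. NH4Cl
Reagents that add atoms: allylmagnesium bromide, C=CC[Mg]Br
Why: Copper-catalysed Grignard opening of a terminal epoxide at its CH2 carbon forms C21–C22; the C–O bond at the stereocentre is untouched, so C23 stays (R).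

Step 12
Reactants: 16 (2R)-hex-5-en-2-ol
Product: 17 1-{[(2R)-hex-5-en-2-yloxy]methyl}-4-methoxybenzene
Conditions: NaH, 4-MeOC6H4CH2Cl, Bu4NI (cat.), DMF, 0 °C to rt
Reagents that add atoms: 4-methoxybenzyl chloride, COc1ccc(CCl)cc1
Why: Williamson etherification; the same benzylic ether as at C3 is chosen so that one oxidant frees both hydroxyls in step 22.

Step 13
Reactants: 17 1-{[(2R)-hex-5-en-2-yloxy]methyl}-4-methoxybenzene
Product: 19 (5R)-5-(4-methoxybenzyloxy)hexan-1-ol, via alkylborane 18 (not isolated)
Conditions: 9-BBN, THF, 0 °C to rt; then NaOH, H2O2, 0 °C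
Reagents that add atoms: hydrogen peroxide, OO
Why: Anti-Markovnikov hydroboration–oxidation; the bulky borane places boron on the terminal carbon (C19) and oxidation proceeds with retention at carbon.

Step 14
Reactants: 19 (5R)-5-(4-methoxybenzyloxy)hexan-1-ol
Product: 20 1-({[(2R)-6-iodohexan-2-yl]oxy}methyl)-4-methoxybenzene
Conditions: iodine, PPh3, imidazole, CH2Cl2, 0 °C to rt
Reagents that add atoms: iodine, [I][I]
Why: Appel-type iodination of a primary alcohol through the oxyphosphonium salt; the secondary benzylic ether is inert.

Step 15
Reactants: 20 1-({[(2R)-6-iodohexan-2-yl]oxy}methyl)-4-methoxybenzene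
Product: 21 [(5R)-5-(4-methoxybenzyloxy)hexyl]triphenylphosphonium iodide
Conditions: PPh3, MeCN, 80 °C
Reagents that add atoms: triphenylphosphine, c1ccc(cc1)P(c1ccccc1)c1ccccc1
Why: SN2 quaternisation of triphenylphosphine by a primary iodide.

Step 16
Reactants: 21 [(5R)-5-(4-methoxybenzyloxy)hexyl]triphenylphosphonium iodide; 14 C18 aldehyde of 13
Product: 23 (18Z)-C3–C24 pyran methyl ketal (C8–OH cis to the oxirane; C23 (R) benzylic ether), via phosphorus ylide 22 (not isolated)
Conditions: 21 (2.5 equiv), NaN(SiMe3)2 (2.4 equiv), THF, 0 °C; then 14, −78 °C to rt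
Reagents that add atoms: none
Why: Wittig olefination with a non-stabilised ylide under lithium-free conditions is kinetically Z-selective through the cis-oxaphosphetane and forms C18=C19. One equivalent of ylide is consumed by the C8 hydroxyl, whose alkoxide is cis to the oxirane and so cannot displace it from the rear.

Step 17
Reactants: 23 (18Z)-C3–C24 pyran methyl ketal (C8–OH cis to the oxirane)
Product: 24 C8 4-nitrobenzoate of 23 with inverted C8 (ester oxygen cis to the C10 chain; trans to the oxirane)
Conditions: 4-O2NC6H4CO2H, PPh3, DIAD, toluene, 0 °C to rt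
Reagents that add atoms: 4-nitrobenzoic acid, O=C(O)c1ccc(cc1)[N+](=O)[O-]
Why: Mitsunobu esterification; SN2 displacement of the oxyphosphonium group by the carboxylate inverts C8. The acidic nitrobenzoic acid is the usual choice for a hindered carbinol.

Step 18
Reactants: 24 C8 4-nitrobenzoate with inverted C8
Product: 25 C8 alcohol with the target configuration at C8 (pyran methyl ketal)
Conditions: K2CO3 (0.5 equiv), MeOH, 0 °C
Reagents that add atoms: none
Why: Transesterification of an activated aryl ester; brief exposure at 0 °C limits Payne migration of the oxirane towards the now trans-disposed C8 alkoxide.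

Step 19
Reactants: 25 C8 alcohol (pyran methyl ketal)
Product: 26 C5 hemiketal of 25 (anomeric centre unset)
Conditions: 0.5 M aq. HCl, THF, 0 °C to rt
Reagents that add atoms: water, O
Why: Acid hydrolysis of a ketose-type methyl ketal through the tertiary oxocarbenium ion; an oxirane flanked by two oxygenated carbons is deactivated towards acid opening, and the benzylic ethers and the alkene are stable.

Step 20
Reactants: 26 C5 hemiketal
Product: 28 (5S)-C5/C8/C9 triol with C3 and C23 benzylic ethers, via open-chain hydroxy ketone 27 (not isolated)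
Conditions: Zn(BH4)2, Et2O, −20 to 0 °C; aq. NH4Cl
Reagents that add atoms: none
Why: Chelation-controlled reduction of an α,β-epoxy ketone; the hemiketal opens to the C5 ketone, zinc bridges the carbonyl and oxirane oxygens, and hydride attacks the face away from C7. This should give the erythro epoxy alcohol, which is (5S).

Step 21
Reactants: 28 (5S)-C5/C8/C9 triol
Product: 29 C5/C8/C9 tris(tert-butyldimethylsilyl) ether of 28
Conditions: TBSOTf, 2,6-lutidine, CH2Cl2, −78 to 0 °C
Reagents that add atoms: tert-butyldimethylsilyl trifluoromethanesulfonate, CC(C)(C)[Si](C)(C)OS(=O)(=O)C(F)(F)F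
Why: Silyl triflate with a hindered base silylates all three secondary hydroxyls, including the vicinal pair, at low temperature, where the oxirane is not opened.

Step 22
Reactants: 29 tris-silyl ether
Product: 30 C3/C23 diol (tris-silyl ether)
Conditions: DDQ, CH2Cl2/pH 7 buffer, 0 °C to rt
Reagents that add atoms: none
Why: Oxidative cleavage of both 4-methoxybenzyl ethers by benzylic hydride abstraction and hydrolysis; silyl ethers, the oxirane and the isolated alkene are not affected.

Step 23
Reactants: 30 C3/C23 diol
Product: 31 C3 aldehyde with free C23 hydroxyl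
Conditions: TEMPO (10 mol %), PhI(OAc)2, CH2Cl2, rt
Reagents that add atoms: none
Why: Oxoammonium oxidation discriminates the primary C3 alcohol from the secondary C23 carbinol and does not over-oxidise.

Step 24
Reactants: 31 C3 aldehyde with free C23 hydroxyl
Product: 32 ethyl (2Z)-enoate of the seco acid (C23–OH free)
Conditions: (2-MeC6H4O)2P(O)CH2CO2Et, NaH, THF, −78 to −20 °C
Reagents that add atoms: ethyl 2-[bis(2-methylphenoxy)phosphoryl]acetate, CCOC(=O)CP(=O)(Oc1ccccc1C)Oc1ccccc1C
Why: Ando variant of the Horner–Wadsworth–Emmons reaction; the electron-poor diaryl phosphonate makes elimination from the first-formed adduct fast, so C2=C3 should form Z under kinetic control. The stabilised anion is too weakly basic to disturb the free C23 hydroxyl or the β-silyloxy aldehyde.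

Step 25
Reactants: 32 ethyl (2Z)-enoate
Product: 33 (2Z,18Z)-seco acid (C23–OH free; C5/C8/C9 silyl ethers)
Conditions: LiOH, THF/MeOH/H2O, 0 °C to rt; then 1 M HCl to pH 4
Reagents that add atoms: lithium hydroxide, [Li+].[OH-]
Why: Saponification of an unhindered ethyl ester; the silyl ethers and the protected epoxy triol are stable to aqueous hydroxide at this temperature.

Step 26
Reactants: 33 (2Z,18Z)-seco acid
Product: 35 tris-silylated 24-membered macrolactone, via mixed anhydride 34 (not isolated)
Conditions: 2-methyl-6-nitrobenzoic anhydride, DMAP, CH2Cl2 (1 mM), rt, slow addition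
Reagents that add atoms: none
Why: Shiina macrolactonisation; the acid is activated as the mixed anhydride and acyl transfer to C23–OH under high dilution closes the ring with retention at C23. Room temperature is chosen to protect the Z-enoate.

Step 27
Reactants: 35 tris-silylated macrolactone
Product: 36 AKML B
Conditions: HF·pyridine, pyridine, THF, 0 °C to rt
Reagents that add atoms: none
Why: Fluoride cleavage of the three silyl ethers under buffered, non-basic conditions avoids both oxirane migration and ring contraction of the δ-hydroxy Z-enoate.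

Compound list

1 | 10-hydroxydecanoic acid | OCCCCCCCCCC(=O)O | starting material
2 | 10-hydroxy-N-methoxy-N-methyldecanamide | OCCCCCCCCCC(=O)N(C)OC | intermediate
3 | 10-(tert-butyldimethylsilyloxy)-N-methoxy-N-methyldecanamide (C9–C18) | CC(C)(C)[Si](C)(C)OCCCCCCCCCC(=O)N(C)OC | intermediate
4 | 2-(furan-2-yl)ethanol | OCCc1ccco1 | starting material
5 | 2-[2-(4-methoxybenzyloxy)ethyl]furan | COc1ccc(COCCc2ccco2)cc1 | intermediate
6 | 5-lithio-2-[2-(4-methoxybenzyloxy)ethyl]furan | [Li]c1ccc(CCOCc2ccc(OC)cc2)o1 | intermediate
7 | 10-(tert-butyldimethylsilyloxy)-1-{5-[2-(4-methoxybenzyloxy)ethyl]furan-2-yl}decan-1-one | CC(C)(C)[Si](C)(C)OCCCCCCCCCC(=O)c1ccc(CCOCc2ccc(OC)cc2)o1 | intermediate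
8 | (1R)-10-(tert-butyldimethylsilyloxy)-1-{5-[2-(4-methoxybenzyloxy)ethyl]furan-2-yl}decan-1-ol (C3–C18 furyl carbinol) | CC(C)(C)[Si](C)(C)OCCCCCCCCC[C@@H](O)c1ccc(CCOCc2ccc(OC)cc2)o1 | intermediate
9 | (4Z,7R)-16-(tert-butyldimethylsilyloxy)-7-hydroxy-1-(4-methoxybenzyloxy)hexadec-4-ene-3,6-dione | CC(C)(C)[Si](C)(C)OCCCCCCCCC[C@@H](O)C(=O)/C=C\C(=O)CCOCc1ccc(OC)cc1 | intermediate
10 | (2R)-2-[9-(tert-butyldimethylsilyloxy)nonyl]-6-hydroxy-6-[2-(4-methoxybenzyloxy)ethyl]-2H-pyran-3(6H)-one (anomeric centre unset) | CC(C)(C)[Si](C)(C)OCCCCCCCCC[C@H]1OC(O)(CCOCc2ccc(OC)cc2)C=CC1=O | intermediate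
11 | (2R,6S)-2-(9-hydroxynonyl)-6-methoxy-6-[2-(4-methoxybenzyloxy)ethyl]-2H-pyran-3(6H)-one (OMe trans to the C10 chain) | OCCCCCCCCC[C@H]1O[C@@](OC)(CCOCc2ccc(OC)cc2)C=CC1=O | intermediate
12 | (2R,3S,6S)-2-(9-hydroxynonyl)-6-methoxy-6-[2-(4-methoxybenzyloxy)ethyl]-3,6-dihydro-2H-pyran-3-ol (C8–OH trans to the C10 chain, cis to OMe) | OCCCCCCCCC[C@H]1O[C@@](OC)(CCOCc2ccc(OC)cc2)C=C[C@@H]1O | intermediate
13 | C6–C7 epoxide of 12; oxirane oxygen, C8–OH and OMe on the ring face opposite to the C10 chain; C9 (R) | OCCCCCCCCC[C@H]1O[C@@](OC)(CCOCc2ccc(OC)cc2)[C@@H]2O[C@@H]2[C@@H]1O | intermediate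
14 | C18 aldehyde of 13 | O=CCCCCCCCC[C@H]1O[C@@](OC)(CCOCc2ccc(OC)cc2)[C@@H]2O[C@@H]2[C@@H]1O | intermediate
15 | (R)-2-methyloxirane | C[C@@H]1CO1 | starting material
16 | (2R)-hex-5-en-2-ol | C[C@@H](O)CCC=C | intermediate
17 | 1-{[(2R)-hex-5-en-2-yloxy]methyl}-4-methoxybenzene | C[C@@H](OCc1ccc(OC)cc1)CCC=C | intermediate
18 | 9-[(5R)-5-(4-methoxybenzyloxy)hexyl]-9-borabicyclo[3.3.1]nonane | C[C@@H](OCc1ccc(OC)cc1)CCCCB1C2CCCC1CCC2 | intermediate
19 | (5R)-5-(4-methoxybenzyloxy)hexan-1-ol | C[C@@H](OCc1ccc(OC)cc1)CCCCO | intermediate
20 | 1-({[(2R)-6-iodohexan-2-yl]oxy}methyl)-4-methoxybenzene | C[C@@H](OCc1ccc(OC)cc1)CCCCI | intermediate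
21 | [(5R)-5-(4-methoxybenzyloxy)hexyl]triphenylphosphonium iodide (C19–C24) | C[C@@H](OCc1ccc(OC)cc1)CCCC[P+](c1ccccc1)(c1ccccc1)c1ccccc1.[I-] | intermediate
22 | [(5R)-5-(4-methoxybenzyloxy)hexylidene]triphenylphosphorane | C[C@@H](OCc1ccc(OC)cc1)CCCC=P(c1ccccc1)(c1ccccc1)c1ccccc1 | intermediate
23 | (18Z)-C3–C24 pyran methyl ketal; C8–OH cis to the oxirane and trans to the C10 chain; C9 (R), C23 (R) benzylic ether | C[C@@H](OCc1ccc(OC)cc1)CCC/C=C\CCCCCCCC[C@H]1O[C@@](OC)(CCOCc2ccc(OC)cc2)[C@@H]2O[C@@H]2[C@@H]1O | intermediate
24 | C8 4-nitrobenzoate with inverted C8 (ester oxygen cis to the C10 chain, trans to the oxirane) | C[C@@H](OCc1ccc(OC)cc1)CCC/C=C\CCCCCCCC[C@H]1O[C@@](OC)(CCOCc2ccc(OC)cc2)[C@@H]2O[C@@H]2[C@H]1OC(=O)c1ccc(cc1)[N+](=O)[O-] | intermediate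
25 | C8 alcohol of 24 (C8–OH cis to the C10 chain, trans to the oxirane) | C[C@@H](OCc1ccc(OC)cc1)CCC/C=C\CCCCCCCC[C@H]1O[C@@](OC)(CCOCc2ccc(OC)cc2)[C@@H]2O[C@@H]2[C@H]1O | intermediate
26 | C5 hemiketal of 25 (anomeric centre unset) | C[C@@H](OCc1ccc(OC)cc1)CCC/C=C\CCCCCCCC[C@H]1OC(O)(CCOCc2ccc(OC)cc2)[C@@H]2O[C@@H]2[C@H]1O | intermediate
27 | open-chain C5 ketone tautomer of 26 (C8, C9 diol; cis-6,7-oxirane) | C[C@@H](OCc1ccc(OC)cc1)CCC/C=C\CCCCCCCC[C@@H](O)[C@H](O)[C@H]1O[C@H]1C(=O)CCOCc1ccc(OC)cc1 | intermediate
28 | (18Z)-6,7-epoxy-3,23-bis(4-methoxybenzyloxy)tetracos-18-ene-5,8,9-triol, configured as 36 at C5–C9 and C23 | C[C@@H](OCc1ccc(OC)cc1)CCC/C=C\CCCCCCCC[C@@H](O)[C@H](O)[C@H]1O[C@H]1[C@@H](O)CCOCc1ccc(OC)cc1 | intermediate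
29 | 5,8,9-tris(tert-butyldimethylsilyl) ether of 28 | C[C@@H](OCc1ccc(OC)cc1)CCC/C=C\CCCCCCCC[C@@H](O[Si](C)(C)C(C)(C)C)[C@H](O[Si](C)(C)C(C)(C)C)[C@H]1O[C@H]1[C@@H](O[Si](C)(C)C(C)(C)C)CCOCc1ccc(OC)cc1 | intermediate
30 | (18Z)-5,8,9-tris(tert-butyldimethylsilyloxy)-6,7-epoxytetracos-18-ene-3,23-diol, configured as 36 | C[C@@H](O)CCC/C=C\CCCCCCCC[C@@H](O[Si](C)(C)C(C)(C)C)[C@H](O[Si](C)(C)C(C)(C)C)[C@H]1O[C@H]1[C@@H](O[Si](C)(C)C(C)(C)C)CCO | intermediate
31 | C3 aldehyde of 30 (C23–OH free) | C[C@@H](O)CCC/C=C\CCCCCCCC[C@@H](O[Si](C)(C)C(C)(C)C)[C@H](O[Si](C)(C)C(C)(C)C)[C@H]1O[C@H]1[C@@H](O[Si](C)(C)C(C)(C)C)CC=O | intermediate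
32 | ethyl (2Z,18Z)-5,8,9-tris(tert-butyldimethylsilyloxy)-6,7-epoxy-23-hydroxytetracosa-2,18-dienoate, configured as 36 | C[C@@H](O)CCC/C=C\CCCCCCCC[C@@H](O[Si](C)(C)C(C)(C)C)[C@H](O[Si](C)(C)C(C)(C)C)[C@H]1O[C@H]1[C@@H](O[Si](C)(C)C(C)(C)C)C/C=C\C(=O)OCC | intermediate
33 | (2Z,18Z)-5,8,9-tris(tert-butyldimethylsilyloxy)-6,7-epoxy-23-hydroxytetracosa-2,18-dienoic acid, configured as 36 | C[C@@H](O)CCC/C=C\CCCCCCCC[C@@H](O[Si](C)(C)C(C)(C)C)[C@H](O[Si](C)(C)C(C)(C)C)[C@H]1O[C@H]1[C@@H](O[Si](C)(C)C(C)(C)C)C/C=C\C(=O)O | intermediate
34 | mixed anhydride of 33 with 2-methyl-6-nitrobenzoic acid | C[C@@H](O)CCC/C=C\CCCCCCCC[C@@H](O[Si](C)(C)C(C)(C)C)[C@H](O[Si](C)(C)C(C)(C)C)[C@H]1O[C@H]1[C@@H](O[Si](C)(C)C(C)(C)C)C/C=C\C(=O)OC(=O)c1c(C)cccc1[N+](=O)[O-] | intermediate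
35 | 5,8,9-tris(tert-butyldimethylsilyl) ether of AKML B | C[C@@H]1CCC/C=C\CCCCCCCC[C@@H](O[Si](C)(C)C(C)(C)C)[C@H](O[Si](C)(C)C(C)(C)C)[C@H]2O[C@H]2[C@@H](O[Si](C)(C)C(C)(C)C)C/C=C\C(=O)O1 | intermediate
36 | AKML B, (2Z,5S,6S,7R,8S,9R,18Z,23R)-6,7-epoxy-5,8,9-trihydroxytetracosa-2,18-dien-23-olide | C[C@@H]1CCC/C=C\CCCCCCCC[C@@H](O)[C@H](O)[C@H]2O[C@H]2[C@@H](O)C/C=C\C(=O)O1 | target

Total step count: 27. Longest linear sequence: 21 steps (from 1 through steps 1, 2, 4–10 and 16–27).

Steps least certain to work

Step 6 (key step). The likely failure is over-oxidation or acid-promoted isomerisation of the Z-enedione to the E isomer, which cannot close, or loss of the silyl ether if the HBr formed is not fully buffered. The fallback separates oxidation from rearrangement. From 8, bromine in methanol with Na2CO3 at −40 °C (Clauson-Kaas-type oxidative methoxylation) should give the isolable 2,5-dimethoxy-2,5-dihydrofuran F1 as a diastereomer mixture. Brief treatment of this bis-ketal with dilute aqueous acid in THF at 0 °C unmasks the enedione under non-oxidising conditions, and ring closure by the C9 hydroxyl returns the route to 10.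

Step 9. The axial methoxy group lies on the same ring face as the directing C8 hydroxyl, so oxygen delivery to that face may be slow. Oxidation of the allylic alcohol to the enone, or epoxidation of the open face, may then compete. The fallback inverts the facial logic. From 12, NBS in aqueous THF should form the bromonium ion on the less hindered lower face and water should open it trans-diaxially at C7, giving the bromohydrin F2 (C6–Br down, C7–OH up). K2CO3 in methanol then closes the C7 alkoxide onto C6 with displacement of bromide, which places the oxirane on the hindered upper face and rejoins the route at 13.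

Step 17. Backside attack at C8 is hindered by the C10 chain and the ring, so the oxyphosphonium intermediate may undergo elimination, or acyl transfer with retention through an acyloxyphosphonium species. The fallback isolates the activated alcohol. From 23, Tf2O and pyridine in CH2Cl2 at −20 °C give the triflate F3. CsOAc with 18-crown-6 in toluene displaces it with inversion to the acetate F4, and K2CO3 in methanol at 0 °C cleaves the acetate to rejoin the route at 25.

Step 20 (with the hydrolysis of step 19). Zinc alkoxides formed from the free C8 and C9 hydroxyls may compete with the oxirane for chelation, or the hemiketal may open too slowly, so that part of the reduction passes through a non-chelated transition state and C5 selectivity is eroded. The fallback reduces a discrete, fully protected acyclic epoxy ketone. From 26, TBSOTf and 2,6-lutidine at −78 °C should silylate the C8 hydroxyl and drain the ring–chain equilibrium by silylating the secondary C9 hydroxyl of the open form, giving the bis-silylated open-chain epoxy ketone F5. Zn(BH4)2 in ether then reduces this plain α,β-epoxy ketone under chelation control to the C5 carbinol F6, and a further silylation returns to 29.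

Step 26. Reversible conjugate addition of DMAP to the activated Z-enoate may cause Z to E isomerisation, deconjugation through a vinylketene is possible, and oligomerisation may compete with closure of the large ring. The fallback avoids activating the enoic acid altogether. From 31, the C23 hydroxyl is esterified with 2-[bis(2-methylphenoxy)phosphoryl]acetic acid (DCC, catalytic DMAP) to give the phosphonoacetate aldehyde F7. Deprotonation with NaH in THF at high dilution and 0 °C should then close C2=C3 and the ring in one intramolecular Z-selective Horner–Wadsworth–Emmons reaction. This rejoins the route at 35 and bypasses steps 24 to 26.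

## Further compounds

F1 | step 6 | (1R)-10-(tert-butyldimethylsilyloxy)-1-{2,5-dimethoxy-5-[2-(4-methoxybenzyloxy)ethyl]-2,5-dihydrofuran-2-yl}decan-1-ol (ketal carbons unset) | CC(C)(C)[Si](C)(C)OCCCCCCCCC[C@@H](O)C1(OC)C=CC(CCOCc2ccc(OC)cc2)(OC)O1
F2 | step 9 | bromohydrin of 12 (C6–Br trans to OMe; C7–OH and C8–OH cis to OMe) | OCCCCCCCCC[C@H]1O[C@@](OC)(CCOCc2ccc(OC)cc2)[C@@H](Br)[C@H](O)[C@@H]1O
F3 | step 17 | C8 trifluoromethanesulfonate of 23 | C[C@@H](OCc1ccc(OC)cc1)CCC/C=C\CCCCCCCC[C@H]1O[C@@](OC)(CCOCc2ccc(OC)cc2)[C@@H]2O[C@@H]2[C@@H]1OS(=O)(=O)C(F)(F)F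
F4 | step 17 | C8 acetate with inverted C8 (acetate of 25) | C[C@@H](OCc1ccc(OC)cc1)CCC/C=C\CCCCCCCC[C@H]1O[C@@](OC)(CCOCc2ccc(OC)cc2)[C@@H]2O[C@@H]2[C@H]1OC(C)=O
F5 | step 20 | 8,9-bis(tert-butyldimethylsilyl) ether of the open-chain C5 ketone 27 | C[C@@H](OCc1ccc(OC)cc1)CCC/C=C\CCCCCCCC[C@@H](O[Si](C)(C)C(C)(C)C)[C@H](O[Si](C)(C)C(C)(C)C)[C@H]1O[C@H]1C(=O)CCOCc1ccc(OC)cc1
F6 | step 20 | (5S)-C5 carbinol from F5 (8,9-bis-silyl ether of 28) | C[C@@H](OCc1ccc(OC)cc1)CCC/C=C\CCCCCCCC[C@@H](O[Si](C)(C)C(C)(C)C)[C@H](O[Si](C)(C)C(C)(C)C)[C@H]1O[C@H]1[C@@H](O)CCOCc1ccc(OC)cc1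
F7 | step 26 | C23 [bis(2-methylphenoxy)phosphoryl]acetate of aldehyde 31 | Cc1ccccc1OP(=O)(CC(=O)O[C@H](C)CCC/C=C\CCCCCCCC[C@@H](O[Si](C)(C)C(C)(C)C)[C@H](O[Si](C)(C)C(C)(C)C)[C@H]2O[C@H]2[C@@H](O[Si](C)(C)C(C)(C)C)CC=O)Oc1ccccc1C
A1 | alternative 1 | diyne ester: (R)-oct-6-yn-2-yl (2Z)-5,8,9-tris(tert-butyldimethylsilyloxy)-6,7-epoxyicos-2-en-18-ynoate, configured as 36 | CC#CCCC[C@@H](C)OC(=O)/C=C\C[C@H](O[Si](C)(C)C(C)(C)C)[C@@H]1O[C@@H]1[C@@H](O[Si](C)(C)C(C)(C)C)[C@H](O[Si](C)(C)C(C)(C)C)CCCCCCCCC#CC
A2 | alternative 1 | macrocyclic 18-yne lactone (tris-silyl ether) | C[C@@H]1CCCC#CCCCCCCCC[C@@H](O[Si](C)(C)C(C)(C)C)[C@H](O[Si](C)(C)C(C)(C)C)[C@H]2O[C@H]2[C@@H](O[Si](C)(C)C(C)(C)C)C/C=C\C(=O)O1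
A3 | alternative 2 | (2S)-2-(tert-butyldimethylsilyloxy)-4-(4-methoxybenzyloxy)butanal (C3–C6) | O=C[C@@H](O[Si](C)(C)C(C)(C)C)CCOCc1ccc(OC)cc1
A4 | alternative 2 | syn-chlorohydrin (C7–Cl, C6–OH) spanning C3 to C9 | C=C[C@H](Cl)[C@@H](O)[C@@H](O[Si](C)(C)C(C)(C)C)CCOCc1ccc(OC)cc1
A5 | alternative 2 | cis-vinyl oxirane spanning C3 to C9 | C=C[C@H]1O[C@H]1[C@@H](O[Si](C)(C)C(C)(C)C)CCOCc2ccc(OC)cc2
A6 | alternative 3 | (2Z)-alkenyl iodide with free C23 hydroxyl (C2–C24; tris-silyl ether) | C[C@@H](O)CCC/C=C\CCCCCCCC[C@@H](O[Si](C)(C)C(C)(C)C)[C@H](O[Si](C)(C)C(C)(C)C)[C@H]1O[C@H]1[C@@H](O[Si](C)(C)C(C)(C)C)C/C=C\I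
A7 | alternative 3 | tris-silylated macrolactone (identical with 35) | C[C@@H]1CCC/C=C\CCCCCCCC[C@@H](O[Si](C)(C)C(C)(C)C)[C@H](O[Si](C)(C)C(C)(C)C)[C@H]2O[C@H]2[C@@H](O[Si](C)(C)C(C)(C)C)C/C=C\C(=O)O1
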